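Numbering used here: butenolide O1, C2 (lactone C=O), C3 (enol carbon), C4 (carries ring A), C5 (quaternary); ring B C1' (benzylic carbon) to C6', with the oxygen on C4' and the epoxide side chain on C3'.
Enabling feature: ring B is a phenol alkylated at C1' (para to O) and C3' (ortho to O), the carbon pattern of a 2,4-disubstituted cyclohex-2-enone, so the phenol is traced back to that enone and ring B is cut at C1'–C6' and C2'–C3'.
These cuts give a butenolide aldehyde with a 3-oxopropyl group on C5 and an epoxide-bearing vinyl ketone; the aldehyde is cut at C5–CH2 (acrolein) and the butenolide at C4–C5 and O1–C2 (arylpyruvate plus glyoxylate); the vinyl ketone comes from 6-methylhept-5-en-2-one.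
Forward: ring A is bought, the butenolide ring is closed first by aldol-lactonisation, the C5 chain is added, ring B is built last by an amine-catalysed Michael/aldol annulation and dehydrogenated to the phenol, and the two benzyl ethers are removed at the end.
Stereochemistry: (R)-C5 from a cinchona-catalysed Michael addition to acrolein, the (R)-oxirane carbon from a Shi epoxidation; the sp3 ring carbon made in the annulation disappears on aromatisation.

Key step: step 8

Assumption: the quinidine-derived 6'-hydroxy catalyst of step 4 is taken to deliver acrolein to the dienolate face that gives (R)-C5; if the sense proves opposite, its quinine-derived pseudoenantiomer is used with nothing else changed.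

Step 1
Reactants: 1 4-hydroxyphenylpyruvic acid
Product: 2 methyl 4-hydroxyphenylpyruvate
Conditions: MeOH, H2SO4 (cat.), rt
Reagents that add atoms: methanol, CO
Why: Fischer esterification of the activated α-keto acid leaves the phenol untouched and provides the ester that later allows lactonisation by transesterification.

Step 2
Reactants: 2 methyl 4-hydroxyphenylpyruvate; 3 methyl glyoxylate
Product: 5 methyl 4-hydroxy-3-(4-hydroxyphenyl)-5-oxo-2,5-dihydrofuran-2-carboxylate (racemic 5-H butenolide), via aldol adduct 4 (not isolated)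
Conditions: 3 (freshly distilled, 2.5 equiv), Et3N (1 equiv), CH2Cl2, 0 °C → rt, slow addition of 2; 1 M HCl work-up
Reagents that add atoms: none
Why: Cross-aldol addition of the enolised arylpyruvate to the non-enolisable, highly electrophilic aldehyde followed by spontaneous lactonisation of the γ-hydroxy α-keto ester (isotetronic acid synthesis) should give the butenolide, excess glyoxylate and slow addition holding back pyruvate self-condensation; C5 is formed racemic and is corrected in step 4.

Step 3
Reactants: 5 methyl 4-hydroxy-3-(4-hydroxyphenyl)-5-oxo-2,5-dihydrofuran-2-carboxylate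
Product: 6 methyl 4-(benzyloxy)-3-[4-(benzyloxy)phenyl]-5-oxo-2,5-dihydrofuran-2-carboxylate (racemic)
Conditions: BnOH (2.2 equiv), PPh3 (2.2 equiv), DIAD (2.2 equiv), THF, 0 °C → rt
Reagents that add atoms: benzyl alcohol, OCc1ccccc1
Why: A double Mitsunobu etherification engages only the two acidic hydroxyls (enol and phenol), so the base-labile C5–H is not benzylated as it could be with benzyl bromide and carbonate.

Step 4
Reactants: 6 methyl 4-(benzyloxy)-3-[4-(benzyloxy)phenyl]-5-oxo-2,5-dihydrofuran-2-carboxylate; 7 acrolein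
Product: 8 methyl (2R)-4-(benzyloxy)-3-[4-(benzyloxy)phenyl]-5-oxo-2-(3-oxopropyl)-2,5-dihydrofuran-2-carboxylate
Conditions: 7 (3 equiv), cupreidine 9-O-(9-phenanthryl) ether (quinidine series, free 6'-OH, 10 mol %), CH2Cl2, −25 °C
Reagents that add atoms: none
Why: In this bifunctional cinchona-catalysed vinylogous Michael addition the quinuclidine removes C5–H to give a planar 2-furanolate (both enantiomers of 6 converge), and acrolein held by the 6'-OH is delivered to one face of the ion-paired dienolate at C5, the conjugation-retaining γ-position, so that (R)-C5 is set by the catalyst.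

Step 5
Reactants: 9 6-methylhept-5-en-2-one
Product: 10 4-[(2R)-3,3-dimethyloxiran-2-yl]butan-2-one
Conditions: D-fructose-derived Shi ketone (0.3 equiv), Oxone (2KHSO5·KHSO4·K2SO4), K2CO3, Bu4NHSO4, MeCN/CH2(OMe)2–aq. Na2B4O7/Na2H2EDTA (pH 10.5), 0 °C
Reagents that add atoms: potassium peroxymonosulfate (KHSO5 of Oxone), [K+].[O-]S(=O)(=O)OO
Why: Shi asymmetric epoxidation, in which the chiral dioxirane transfers oxygen through a spiro transition state to the electron-rich trisubstituted alkene, should set the (R) configuration at the oxirane CH as is usual for 2-methylalk-2-enes with this catalyst enantiomer.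

Step 6
Reactants: 10 4-[(2R)-3,3-dimethyloxiran-2-yl]butan-2-one
Product: 11 1-(dimethylamino)-5-[(2R)-3,3-dimethyloxiran-2-yl]pentan-3-one
Conditions: LiN(iPr)2 (LDA), THF, −78 °C (ketone added to base); then CH2=NMe2+ I−, −78 °C → rt
Reagents that add atoms: N,N-dimethylmethyleneiminium iodide (Eschenmoser's salt), C=[N+](C)C.[I-]
Why: Kinetic deprotonation at the methyl group and Mannich reaction of the lithium enolate with the preformed iminium salt add the one carbon needed, the oxirane being safe because attack by this enolate would be a disfavoured 5-(enolendo)-exo-tet closure.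

Step 7
Reactants: 11 1-(dimethylamino)-5-[(2R)-3,3-dimethyloxiran-2-yl]pentan-3-one
Product: 13 5-[(2R)-3,3-dimethyloxiran-2-yl]pent-1-en-3-one, via methiodide 12 (not isolated)
Conditions: MeI, Et2O, rt; then sat. aq. NaHCO3/CH2Cl2, rt; product kept cold over BHT and used at once
Reagents that add atoms: none
Why: N-Quaternisation followed by E1cB elimination of trimethylamine from the β-ammonium ketone under bicarbonate is the standard Mannich-base route to vinyl ketones and keeps acid away from the oxirane.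

Step 8
Reactants: 8 methyl (2R)-4-(benzyloxy)-3-[4-(benzyloxy)phenyl]-5-oxo-2-(3-oxopropyl)-2,5-dihydrofuran-2-carboxylate; 13 5-[(2R)-3,3-dimethyloxiran-2-yl]pent-1-en-3-one
Product: 16 methyl (2R)-4-(benzyloxy)-3-[4-(benzyloxy)phenyl]-2-[(3-{[(2R)-3,3-dimethyloxiran-2-yl]methyl}-4-oxocyclohex-2-en-1-yl)methyl]-5-oxo-2,5-dihydrofuran-2-carboxylate (epimers at cyclohexenyl C1), via keto aldehyde 14 (not isolated), via ketol 15 (not isolated)
Conditions: 13 (1.5 equiv), (S)-2-[methoxy(diphenyl)methyl]pyrrolidine (10 mol %), ethyl 3,4-dihydroxybenzoate (20 mol %), CHCl3, 4 °C → rt; then pyrrolidine/AcOH (30 mol % each), rt → 40 °C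
Reagents that add atoms: none
Why: The hindered pyrrolidine converts aldehyde 8 into an enamine whose nucleophilic carbon (the later C1') adds to the terminal carbon of vinyl ketone 13 (the later C6'), and hydrolysis releases keto aldehyde 14; pyrrolidinium acetate then brings about aldol addition of the ketone α'-carbon (later C3') to the formyl carbon (later C2') and dehydration of ketol 15 to the conjugated enone. The closest known reaction type is the secondary-amine-catalysed Michael addition of aldehydes to alkyl vinyl ketones followed by aldol condensation, an organocatalytic Robinson annulation to 4-substituted and 2,4-disubstituted cyclohex-2-enones. Ring B closes in a 6-(enolendo)-exo-trig aldol step. The one new sp3 centre (the former aldehyde α-carbon) is biased by the chiral amine but is left unassigned because aromatisation removes it, and C5 and the oxirane carbon take no part. The selectivity required is closure through the α'-carbon, and the substrate secures it because every other enol–carbonyl pairing in 14 would give a four-membered ring, so the side chain lands ortho to the future phenol oxygen by connectivity alone. The near-neutral amine/acetate medium is chosen to spare the oxirane, the methyl ester and the lactone and to keep retro-Michael loss of the C5 chain slow.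

Step 9
Reactants: 16 methyl (2R)-4-(benzyloxy)-3-[4-(benzyloxy)phenyl]-2-[(3-{[(2R)-3,3-dimethyloxiran-2-yl]methyl}-4-oxocyclohex-2-en-1-yl)methyl]-5-oxo-2,5-dihydrofuran-2-carboxylate
Product: 17 methyl (2R)-4-(benzyloxy)-3-[4-(benzyloxy)phenyl]-2-[(3-{[(2R)-3,3-dimethyloxiran-2-yl]methyl}-4-[(trimethylsilyl)oxy]cyclohexa-2,4-dien-1-yl)methyl]-5-oxo-2,5-dihydrofuran-2-carboxylate
Conditions: LiN(iPr)2 (LDA, 1.3 equiv), TMSCl (3 equiv, present during deprotonation), THF, −78 °C; Et3N, pentane, filtration; used crude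
Reagents that add atoms: chlorotrimethylsilane, C[Si](C)(C)Cl
Why: Kinetic α'-deprotonation of the cyclohex-2-enone and immediate O-silylation should give the cross-conjugated 2-silyloxy diene, the in situ quench leaving the enolate no time to attack the neighbouring ester.

Step 10
Reactants: 17 methyl (2R)-4-(benzyloxy)-3-[4-(benzyloxy)phenyl]-2-[(3-{[(2R)-3,3-dimethyloxiran-2-yl]methyl}-4-[(trimethylsilyl)oxy]cyclohexa-2,4-dien-1-yl)methyl]-5-oxo-2,5-dihydrofuran-2-carboxylate
Product: 19 methyl (2R)-4-(benzyloxy)-3-[4-(benzyloxy)phenyl]-2-[(3-{[(2R)-3,3-dimethyloxiran-2-yl]methyl}-4-hydroxyphenyl)methyl]-5-oxo-2,5-dihydrofuran-2-carboxylate, via cyclohexadienone 18 (not isolated)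
Conditions: Pd(OAc)2 (1.1 equiv), NaHCO3 (2 equiv), MeCN, rt; filtration through neutral alumina
Reagents that add atoms: none
Why: In this Saegusa–Ito oxidation Pd(OAc)2 (divalent palladium) converts the silyl dienol ether into a palladium enolate, β-hydride elimination gives the 4H-cyclohexa-2,5-dienone, and this tautomerises to the phenol, while NaHCO3 takes up the acetic acid so that the new ortho phenol does not open the oxirane.

Step 11
Reactants: 19 methyl (2R)-4-(benzyloxy)-3-[4-(benzyloxy)phenyl]-2-[(3-{[(2R)-3,3-dimethyloxiran-2-yl]methyl}-4-hydroxyphenyl)methyl]-5-oxo-2,5-dihydrofuran-2-carboxylate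
Product: 20 methyl (2R)-2-[(3-{[(2R)-3,3-dimethyloxiran-2-yl]methyl}-4-hydroxyphenyl)methyl]-4-hydroxy-3-(4-hydroxyphenyl)-5-oxo-2,5-dihydrofuran-2-carboxylate (target CNP0331593.1)
Conditions: H2 (1 atm), Pd/C (10 % Pd on carbon), EtOAc, rt, stopped at full conversion; neutral work-up
Reagents that add atoms: none
Why: Hydrogenolysis of the benzyl enol ether and the aryl benzyl ether under neutral conditions should free both hydroxyls without reducing the tetrasubstituted butenolide alkene or the non-benzylic trialkyl oxirane, and no acid or base is present to trigger phenol–oxirane cyclisation.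

Compound list
1 | 4-hydroxyphenylpyruvic acid | O=C(O)C(=O)Cc1ccc(O)cc1 | starting material
2 | methyl 4-hydroxyphenylpyruvate | COC(=O)C(=O)Cc1ccc(O)cc1 | intermediate
3 | methyl glyoxylate | COC(=O)C=O | starting material
4 | dimethyl 2-hydroxy-3-(4-hydroxyphenyl)-4-oxopentanedioate (aldol adduct, not isolated) | COC(=O)C(O)C(c1ccc(O)cc1)C(=O)C(=O)OC | intermediate
5 | methyl 4-hydroxy-3-(4-hydroxyphenyl)-5-oxo-2,5-dihydrofuran-2-carboxylate (racemic) | COC(=O)C1OC(=O)C(O)=C1c1ccc(O)cc1 | intermediate
6 | methyl 4-(benzyloxy)-3-[4-(benzyloxy)phenyl]-5-oxo-2,5-dihydrofuran-2-carboxylate (racemic) | COC(=O)C1OC(=O)C(OCc2ccccc2)=C1c1ccc(OCc2ccccc2)cc1 | intermediate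
7 | acrolein | C=CC=O | starting material
8 | methyl (2R)-4-(benzyloxy)-3-[4-(benzyloxy)phenyl]-5-oxo-2-(3-oxopropyl)-2,5-dihydrofuran-2-carboxylate | COC(=O)[C@]1(CCC=O)OC(=O)C(OCc2ccccc2)=C1c1ccc(OCc2ccccc2)cc1 | intermediate
9 | 6-methylhept-5-en-2-one | CC(=O)CCC=C(C)C | starting material
10 | 4-[(2R)-3,3-dimethyloxiran-2-yl]butan-2-one | CC(=O)CC[C@H]1OC1(C)C | intermediate
11 | 1-(dimethylamino)-5-[(2R)-3,3-dimethyloxiran-2-yl]pentan-3-one | CN(C)CCC(=O)CC[C@H]1OC1(C)C | intermediate
12 | 5-[(2R)-3,3-dimethyloxiran-2-yl]-N,N,N-trimethyl-3-oxopentan-1-aminium iodide (not isolated) | C[N+](C)(C)CCC(=O)CC[C@H]1OC1(C)C.[I-] | intermediate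
13 | 5-[(2R)-3,3-dimethyloxiran-2-yl]pent-1-en-3-one | C=CC(=O)CC[C@H]1OC1(C)C | intermediate
14 | methyl (2R)-4-(benzyloxy)-3-[4-(benzyloxy)phenyl]-2-{7-[(2R)-3,3-dimethyloxiran-2-yl]-2-formyl-5-oxoheptyl}-5-oxo-2,5-dihydrofuran-2-carboxylate (keto aldehyde, not isolated) | COC(=O)[C@]1(CC(C=O)CCC(=O)CC[C@H]2OC2(C)C)OC(=O)C(OCc2ccccc2)=C1c1ccc(OCc2ccccc2)cc1 | intermediate
15 | methyl (2R)-4-(benzyloxy)-3-[4-(benzyloxy)phenyl]-2-[(3-{[(2R)-3,3-dimethyloxiran-2-yl]methyl}-2-hydroxy-4-oxocyclohexyl)methyl]-5-oxo-2,5-dihydrofuran-2-carboxylate (ketol, not isolated) | COC(=O)[C@]1(CC2CCC(=O)C(C[C@H]3OC3(C)C)C2O)OC(=O)C(OCc2ccccc2)=C1c1ccc(OCc2ccccc2)cc1 | intermediate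
16 | methyl (2R)-4-(benzyloxy)-3-[4-(benzyloxy)phenyl]-2-[(3-{[(2R)-3,3-dimethyloxiran-2-yl]methyl}-4-oxocyclohex-2-en-1-yl)methyl]-5-oxo-2,5-dihydrofuran-2-carboxylate | COC(=O)[C@]1(CC2C=C(C[C@H]3OC3(C)C)C(=O)CC2)OC(=O)C(OCc2ccccc2)=C1c1ccc(OCc2ccccc2)cc1 | intermediate
17 | methyl (2R)-4-(benzyloxy)-3-[4-(benzyloxy)phenyl]-2-[(3-{[(2R)-3,3-dimethyloxiran-2-yl]methyl}-4-[(trimethylsilyl)oxy]cyclohexa-2,4-dien-1-yl)methyl]-5-oxo-2,5-dihydrofuran-2-carboxylate | COC(=O)[C@]1(CC2C=C(C[C@H]3OC3(C)C)C(O[Si](C)(C)C)=CC2)OC(=O)C(OCc2ccccc2)=C1c1ccc(OCc2ccccc2)cc1 | intermediate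
18 | methyl (2R)-4-(benzyloxy)-3-[4-(benzyloxy)phenyl]-2-[(3-{[(2R)-3,3-dimethyloxiran-2-yl]methyl}-4-oxocyclohexa-2,5-dien-1-yl)methyl]-5-oxo-2,5-dihydrofuran-2-carboxylate (not isolated) | COC(=O)[C@]1(CC2C=C(C[C@H]3OC3(C)C)C(=O)C=C2)OC(=O)C(OCc2ccccc2)=C1c1ccc(OCc2ccccc2)cc1 | intermediate
19 | methyl (2R)-4-(benzyloxy)-3-[4-(benzyloxy)phenyl]-2-[(3-{[(2R)-3,3-dimethyloxiran-2-yl]methyl}-4-hydroxyphenyl)methyl]-5-oxo-2,5-dihydrofuran-2-carboxylate | COC(=O)[C@]1(Cc2ccc(O)c(C[C@H]3OC3(C)C)c2)OC(=O)C(OCc2ccccc2)=C1c1ccc(OCc2ccccc2)cc1 | intermediate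
20 | methyl (2R)-2-[(3-{[(2R)-3,3-dimethyloxiran-2-yl]methyl}-4-hydroxyphenyl)methyl]-4-hydroxy-3-(4-hydroxyphenyl)-5-oxo-2,5-dihydrofuran-2-carboxylate | COC(=O)[C@]1(Cc2ccc(O)c(C[C@H]3OC3(C)C)c2)OC(=O)C(O)=C1c1ccc(O)cc1 | target

Total step count: 11. Longest linear sequence: 8 steps (steps 1, 2, 3, 4, 8, 9, 10, 11 from 4-hydroxyphenylpyruvic acid); the vinyl ketone branch (steps 5 to 7) joins at step 8.

Steps most likely to fail

Step 4. What may go wrong is poor facial discrimination at the planar furanolate (low enantiomeric purity at C5), attack through C3 instead of C5, or amine-induced oligomerisation of acrolein. The fallback sets out from 6 and returns at 8, replacing the conjugate addition by an allylation and adjusting the oxidation level afterwards. Palladium-catalysed asymmetric allylic alkylation of 6 with allyl methyl carbonate, Pd2(dba)3·CHCl3 (zerovalent palladium) and the DACH-phenyl bisphosphine (Trost) ligand of the appropriate handedness in CH2Cl2 should give methyl (2R)-4-(benzyloxy)-3-[4-(benzyloxy)phenyl]-5-oxo-2-(prop-2-en-1-yl)-2,5-dihydrofuran-2-carboxylate F1. Anti-Markovnikov hydroboration of the terminal alkene with 9-BBN in THF would give the B-alkyl-9-borabicyclo[3.3.1]nonane F2, which is oxidised in the same flask with NaBO3·4H2O to the 3-hydroxypropyl butenolide F3. Dess–Martin periodinane with NaHCO3 in CH2Cl2 then gives aldehyde 8.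

Step 8. What may go wrong is opening of the oxirane by the amine or the acetic acid during the two-stage annulation, sluggish aldol closure under conditions mild enough for the oxirane, or slow retro-Michael erosion at C5. The fallback sets out from 9 and 8 and returns at 16, carrying the alkene through the annulation and introducing the epoxide afterwards. Ketone 9 is taken through the operations of steps 6 and 7: kinetic Mannich reaction gives 1-(dimethylamino)-7-methyloct-6-en-3-one F4, methylation gives the methiodide N,N,N,7-tetramethyl-3-oxooct-6-en-1-aminium iodide F5, and bicarbonate elimination gives 7-methylocta-1,6-dien-3-one F6. Annulation of F6 with 8 under the amine catalysis of step 8, now free to use a stronger condensing agent such as dibenzylammonium trifluoroacetate, should pass through the keto aldehyde with a 2-formyl-9-methyl-5-oxodec-8-enyl chain F7 and the corresponding ketol F8 to the prenyl-substituted cyclohexenone F9. Shi epoxidation of F9 with the D-fructose-derived ketone and Oxone at 0 °C, selective for the only electron-rich trisubstituted alkene, would give 16 with the (R)-oxirane set by the catalyst.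

Step 10. What may go wrong is acid- or palladium-promoted attack of the newly formed ortho phenol on the oxirane, or protodesilylation of 17 back to the enone before palladation. The fallback sets out from 16 and returns at 19, using selenium-based dehydrogenation instead of palladium. The kinetic lithium enolate of 16 (LDA, THF, −78 °C) is trapped with PhSeCl to give the α'-selenide, the 5-(phenylselanyl)-4-oxocyclohex-2-enyl compound F10. Oxidation with NaIO4 and NaHCO3 in aqueous THF at 0 °C gives the selenoxide F11, which undergoes syn-elimination below room temperature to dienone 18, and this tautomerises to phenol 19 under bicarbonate buffering.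

Further compounds
F1 | step 4 | methyl (2R)-4-(benzyloxy)-3-[4-(benzyloxy)phenyl]-5-oxo-2-(prop-2-en-1-yl)-2,5-dihydrofuran-2-carboxylate | COC(=O)[C@]1(CC=C)OC(=O)C(OCc2ccccc2)=C1c1ccc(OCc2ccccc2)cc1
F2 | step 4 | methyl (2R)-4-(benzyloxy)-3-[4-(benzyloxy)phenyl]-2-[3-(9-borabicyclo[3.3.1]nonan-9-yl)propyl]-5-oxo-2,5-dihydrofuran-2-carboxylate | COC(=O)[C@]1(CCCB2C3CCCC2CCC3)OC(=O)C(OCc2ccccc2)=C1c1ccc(OCc2ccccc2)cc1
F3 | step 4 | methyl (2R)-4-(benzyloxy)-3-[4-(benzyloxy)phenyl]-2-(3-hydroxypropyl)-5-oxo-2,5-dihydrofuran-2-carboxylate | COC(=O)[C@]1(CCCO)OC(=O)C(OCc2ccccc2)=C1c1ccc(OCc2ccccc2)cc1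
F4 | step 8 | 1-(dimethylamino)-7-methyloct-6-en-3-one | CN(C)CCC(=O)CCC=C(C)C
F5 | step 8 | N,N,N,7-tetramethyl-3-oxooct-6-en-1-aminium iodide | C[N+](C)(C)CCC(=O)CCC=C(C)C.[I-]
F6 | step 8 | 7-methylocta-1,6-dien-3-one | C=CC(=O)CCC=C(C)C
F7 | step 8 | methyl (2R)-4-(benzyloxy)-3-[4-(benzyloxy)phenyl]-2-(2-formyl-9-methyl-5-oxodec-8-en-1-yl)-5-oxo-2,5-dihydrofuran-2-carboxylate | COC(=O)[C@]1(CC(C=O)CCC(=O)CCC=C(C)C)OC(=O)C(OCc2ccccc2)=C1c1ccc(OCc2ccccc2)cc1
F8 | step 8 | methyl (2R)-4-(benzyloxy)-3-[4-(benzyloxy)phenyl]-2-{[2-hydroxy-3-(3-methylbut-2-en-1-yl)-4-oxocyclohexyl]methyl}-5-oxo-2,5-dihydrofuran-2-carboxylate | COC(=O)[C@]1(CC2CCC(=O)C(CC=C(C)C)C2O)OC(=O)C(OCc2ccccc2)=C1c1ccc(OCc2ccccc2)cc1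
F9 | step 8 | methyl (2R)-4-(benzyloxy)-3-[4-(benzyloxy)phenyl]-2-{[3-(3-methylbut-2-en-1-yl)-4-oxocyclohex-2-en-1-yl]methyl}-5-oxo-2,5-dihydrofuran-2-carboxylate | COC(=O)[C@]1(CC2C=C(CC=C(C)C)C(=O)CC2)OC(=O)C(OCc2ccccc2)=C1c1ccc(OCc2ccccc2)cc1
F10 | step 10 | methyl (2R)-4-(benzyloxy)-3-[4-(benzyloxy)phenyl]-2-[(3-{[(2R)-3,3-dimethyloxiran-2-yl]methyl}-4-oxo-5-(phenylselanyl)cyclohex-2-en-1-yl)methyl]-5-oxo-2,5-dihydrofuran-2-carboxylate | COC(=O)[C@]1(CC2C=C(C[C@H]3OC3(C)C)C(=O)C([Se]c3ccccc3)C2)OC(=O)C(OCc2ccccc2)=C1c1ccc(OCc2ccccc2)cc1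
F11 | step 10 | methyl (2R)-2-[(5-(benzeneseleninyl)-3-{[(2R)-3,3-dimethyloxiran-2-yl]methyl}-4-oxocyclohex-2-en-1-yl)methyl]-4-(benzyloxy)-3-[4-(benzyloxy)phenyl]-5-oxo-2,5-dihydrofuran-2-carboxylate | COC(=O)[C@]1(CC2C=C(C[C@H]3OC3(C)C)C(=O)C([Se](=O)c3ccccc3)C2)OC(=O)C(OCc2ccccc2)=C1c1ccc(OCc2ccccc2)cc1
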